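**Strategy**

The dihydrofuran ring (ring B) is cut at the aryl ether bond O1–C7a and at C2–C3. C7a lies para to the C5 acrylate on the benzo ring (ring A), so a C7a–F bond is open to SNAr; C3 is benzylic and its CH2OH carbon can be an imide carbonyl, so C3 is an enolate carbon; C2 with O1 is the carbonyl group of protected syringaldehyde. One telescoped operation, an auxiliary-controlled Evans syn-aldol addition followed by ring closure of the aldol oxygen onto the fluoroarene, forms both bonds and both stereocentres. The precursor is the (S)-4-isopropyloxazolidinone imide of a 2-fluoro-3-methoxyphenylacetic acid that carries the tert-butyl acrylate para to fluorine.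

Key step: step 5

Assumption: benzofuran numbering is used (O1, C2, C3, C3a, C4–C7, C7a), the target is read as the trans-(2S,3R) isomer, and 2-(2-fluoro-3-methoxyphenyl)acetic acid is taken as a catalogue compound.

**Route**

Step 1
Reactants: 1 2-(2-fluoro-3-methoxyphenyl)acetic acid; 2 (S)-4-isopropyloxazolidin-2-one
Product: 4 (S)-3-[2-(2-fluoro-3-methoxyphenyl)acetyl]-4-isopropyloxazolidin-2-one, via mixed pivalic anhydride 3 (not isolated)
Conditions: PivCl, Et3N, THF, −20 °C; then 2, LiCl, −20 °C to rt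
Reagents that add atoms: none
Why: N-acylation of an oxazolidinone through a mixed anhydride (auxiliary attachment); the LiCl-activated oxazolidinone attacks the less hindered arylacetyl carbonyl, and the auxiliary stereocentre is not touched.

Step 2
Reactants: 4 (S)-3-[2-(2-fluoro-3-methoxyphenyl)acetyl]-4-isopropyloxazolidin-2-one
Product: 5 (S)-3-{2-[2-fluoro-3-methoxy-5-(4,4,5,5-tetramethyl-1,3,2-dioxaborolan-2-yl)phenyl]acetyl}-4-isopropyloxazolidin-2-one
Conditions: [Ir(OMe)(cod)]2 (1.5 mol%), 4,4'-di-tert-butyl-2,2'-bipyridine (3 mol%), B2pin2 (1.0 equiv), THF, 70 °C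
Reagents that add atoms: bis(pinacolato)diboron, CC1(C)OB(OC1(C)C)B1OC(C)(C)C(C)(C)O1
Why: Iridium-catalysed aromatic C–H borylation is sterically governed, and in this 1,2,3-trisubstituted benzene the C–H para to fluorine is the only one without an ortho substituent; the isopropyl auxiliary offers no competing arene C–H.

Step 3
Reactants: 5 (S)-3-{2-[2-fluoro-3-methoxy-5-(4,4,5,5-tetramethyl-1,3,2-dioxaborolan-2-yl)phenyl]acetyl}-4-isopropyloxazolidin-2-one; 6 tert-butyl acrylate
Product: 7 tert-butyl (E)-3-{4-fluoro-3-methoxy-5-[2-((S)-4-isopropyl-2-oxooxazolidin-3-yl)-2-oxoethyl]phenyl}acrylate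
Conditions: Pd(OAc)2 (5 mol%), 2,9-dimethyl-1,10-phenanthroline (6 mol%), O2 (1 atm), DMA, 50 °C
Reagents that add atoms: none
Why: Oxidative (boron) Heck reaction: the aryl group passes from boron to divalent palladium, syn-carbopalladation of the acrylate and syn-β-hydride elimination give the (E)-cinnamate, and O2 reoxidises zerovalent palladium; the base-free conditions spare the imide.

Step 4
Reactants: 8 syringaldehyde (4-hydroxy-3,5-dimethoxybenzaldehyde)
Product: 9 3,5-dimethoxy-4-(methoxymethoxy)benzaldehyde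
Conditions: MOMCl, iPr2NEt, CH2Cl2, 0 °C to rt
Reagents that add atoms: chloromethyl methyl ether (MOMCl), COCCl
Why: O-alkylation of the phenol (Williamson-type) gives a MOM ether that withstands the boron Lewis acid, carbonate base and fluoride of step 5; the aldehyde is not touched.

Step 5
Reactants: 7 tert-butyl (E)-3-{4-fluoro-3-methoxy-5-[2-((S)-4-isopropyl-2-oxooxazolidin-3-yl)-2-oxoethyl]phenyl}acrylate; 9 3,5-dimethoxy-4-(methoxymethoxy)benzaldehyde
Product: 12 tert-butyl (E)-3-{(2S,3S)-3-[(S)-4-isopropyl-2-oxooxazolidine-3-carbonyl]-7-methoxy-2-[3,5-dimethoxy-4-(methoxymethoxy)phenyl]-2,3-dihydrobenzofuran-5-yl}acrylate, via (Z)-dibutylboron enolate 10 (not isolated), via syn-aldol adduct 11 (not isolated)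
Conditions: Bu2BOTf, iPr2NEt, CH2Cl2, −78 to 0 °C; 9, −78 to 0 °C; pH 7 buffer/MeOH quench, solvent switch without purification; Cs2CO3, DMF, −20 to 0 °C
Reagents that add atoms: none
Why: Soft enolisation with Bu2BOTf/iPr2NEt gives the (Z)-boron enolate 10, which adds to aldehyde 9 through a closed Zimmerman–Traxler chair to form C2–C3 (Evans syn-aldol); after hydrolytic release of boron, Cs2CO3 unveils the C2 alkoxide, which attacks the C7a–F carbon of ring A through a Meisenheimer adduct stabilised by the para acrylate and expels fluoride to form O1–C7a. The closest known reaction types are the Evans boron aldol of N-arylacetyl oxazolidinones with aromatic aldehydes and the intramolecular SNAr etherification of ortho-fluoroaryl alkoxides. Ring B is the only ring closed, in a 5-exo-trig addition–elimination at the arene carbon. C3 is set by the (S)-isopropyl group of the auxiliary, which blocks one face of the dipole-minimised enolate, and C2 by the chair transition state with the aryl group of 9 equatorial, which gives the syn-(2S,3S) adduct; ring closure retains both centres and turns syn into 2,3-trans, which is also the thermodynamic arrangement should the acidic C3–H epimerise. The step needs chemoselective enolisation (only the imide CH2 is acidic and boron enolates do not add to the cinnamate), face selectivity (auxiliary) and ring closure faster than retro-aldol, dehydration or acyl transfer of the aldolate, for which the acceptor para to fluorine, the five-membered transition state and the low temperature are relied on.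

Step 6
Reactants: 12 tert-butyl (E)-3-{(2S,3S)-3-[(S)-4-isopropyl-2-oxooxazolidine-3-carbonyl]-7-methoxy-2-[3,5-dimethoxy-4-(methoxymethoxy)phenyl]-2,3-dihydrobenzofuran-5-yl}acrylate
Product: 13 tert-butyl (E)-3-{(2S,3R)-3-(hydroxymethyl)-7-methoxy-2-[3,5-dimethoxy-4-(methoxymethoxy)phenyl]-2,3-dihydrobenzofuran-5-yl}acrylate
Conditions: LiBH4, H2O (1 equiv), THF, 0 °C
Reagents that add atoms: none
Why: Reductive cleavage of the N-acyl oxazolidinone by hydride attack at the activated exocyclic carbonyl gives the primary alcohol and releases the auxiliary; the tert-butyl cinnamate and MOM ether are inert to LiBH4 at 0 °C, and the C3 descriptor changes from S to R only through the priority rules.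

Step 7
Reactants: 13 tert-butyl (E)-3-{(2S,3R)-3-(hydroxymethyl)-7-methoxy-2-[3,5-dimethoxy-4-(methoxymethoxy)phenyl]-2,3-dihydrobenzofuran-5-yl}acrylate
Product: 14 (E)-3-[(2S,3R)-2-(4-hydroxy-3,5-dimethoxyphenyl)-3-(hydroxymethyl)-7-methoxy-2,3-dihydrobenzofuran-5-yl]acrylic acid
Conditions: TFA/CH2Cl2/H2O, 0 °C to rt; then aq. NaHCO3/MeOH work-up
Reagents that add atoms: none
Why: Global acidolysis: E1 loss of isobutene from the tert-butyl ester and acetal hydrolysis of the MOM ether; any reversible ionisation of the benzylic C2–O1 bond re-closes to the trans ring because C3 is now a fixed stereocentre, and the basic work-up cleaves any trifluoroacetate of the primary alcohol.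

**Compound list**

1 | 2-(2-fluoro-3-methoxyphenyl)acetic acid | COc1cccc(CC(=O)O)c1F | starting material
2 | (S)-4-isopropyloxazolidin-2-one | CC(C)[C@H]1COC(=O)N1 | starting material
3 | 2-(2-fluoro-3-methoxyphenyl)acetic pivalic anhydride | COc1cccc(CC(=O)OC(=O)C(C)(C)C)c1F | intermediate
4 | (S)-3-[2-(2-fluoro-3-methoxyphenyl)acetyl]-4-isopropyloxazolidin-2-one | COc1cccc(CC(=O)N2[C@@H](C(C)C)COC2=O)c1F | intermediate
5 | (S)-3-{2-[2-fluoro-3-methoxy-5-(4,4,5,5-tetramethyl-1,3,2-dioxaborolan-2-yl)phenyl]acetyl}-4-isopropyloxazolidin-2-one | COc1cc(B2OC(C)(C)C(C)(C)O2)cc(CC(=O)N3[C@@H](C(C)C)COC3=O)c1F | intermediate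
6 | tert-butyl acrylate | C=CC(=O)OC(C)(C)C | starting material
7 | tert-butyl (E)-3-{4-fluoro-3-methoxy-5-[2-((S)-4-isopropyl-2-oxooxazolidin-3-yl)-2-oxoethyl]phenyl}acrylate | COc1cc(/C=C/C(=O)OC(C)(C)C)cc(CC(=O)N2[C@@H](C(C)C)COC2=O)c1F | intermediate
8 | syringaldehyde (4-hydroxy-3,5-dimethoxybenzaldehyde) | COc1cc(C=O)cc(OC)c1O | starting material
9 | 3,5-dimethoxy-4-(methoxymethoxy)benzaldehyde | COCOc1c(OC)cc(C=O)cc1OC | intermediate
10 | (Z)-dibutylboron enolate of 7 | CCCCB(CCCC)O/C(=C\c1cc(/C=C/C(=O)OC(C)(C)C)cc(OC)c1F)N1[C@@H](C(C)C)COC1=O | intermediate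
11 | tert-butyl (E)-3-{3-[(2S,3S)-3-hydroxy-1-((S)-4-isopropyl-2-oxooxazolidin-3-yl)-3-(3,5-dimethoxy-4-(methoxymethoxy)phenyl)-1-oxopropan-2-yl]-4-fluoro-5-methoxyphenyl}acrylate (syn-aldol adduct) | COCOc1c(OC)cc([C@@H](O)[C@@H](C(=O)N2[C@@H](C(C)C)COC2=O)c2cc(/C=C/C(=O)OC(C)(C)C)cc(OC)c2F)cc1OC | intermediate
12 | tert-butyl (E)-3-{(2S,3S)-3-[(S)-4-isopropyl-2-oxooxazolidine-3-carbonyl]-7-methoxy-2-[3,5-dimethoxy-4-(methoxymethoxy)phenyl]-2,3-dihydrobenzofuran-5-yl}acrylate | COCOc1c(OC)cc([C@H]2Oc3c(OC)cc(/C=C/C(=O)OC(C)(C)C)cc3[C@@H]2C(=O)N4[C@@H](C(C)C)COC4=O)cc1OC | intermediate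
13 | tert-butyl (E)-3-{(2S,3R)-3-(hydroxymethyl)-7-methoxy-2-[3,5-dimethoxy-4-(methoxymethoxy)phenyl]-2,3-dihydrobenzofuran-5-yl}acrylate | COCOc1c(OC)cc([C@H]2Oc3c(OC)cc(/C=C/C(=O)OC(C)(C)C)cc3[C@@H]2CO)cc1OC | intermediate
14 | (E)-3-[(2S,3R)-2-(4-hydroxy-3,5-dimethoxyphenyl)-3-(hydroxymethyl)-7-methoxy-2,3-dihydrobenzofuran-5-yl]acrylic acid | COc1cc([C@H]2Oc3c(OC)cc(/C=C/C(=O)O)cc3[C@@H]2CO)cc(OC)c1O | target

**Step count**

Total steps: 7. Longest linear sequence: 6 (steps 1, 2, 3, 5, 6, 7; step 4 is the side branch).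

**Steps most likely to fail**

Step 5 (key step). Once the aldol oxygen is unveiled as an alkoxide next to the acidic imide, retro-aldol cleavage, dehydration or acyl transfer onto the auxiliary may outrun ring closure and erode the configuration at C2. Fallback: the aldol stage is run alone and the syn-aldol adduct 11 is isolated. LiBH4 removes the auxiliary and should give tert-butyl (E)-3-{3-[(1S,2R)-1,3-dihydroxy-1-(3,5-dimethoxy-4-(methoxymethoxy)phenyl)propan-2-yl]-4-fluoro-5-methoxyphenyl}acrylate F1. Its primary hydroxyl is tritylated (TrCl, pyridine) to tert-butyl (E)-3-{4-fluoro-3-[(1S,2R)-1-hydroxy-1-(3,5-dimethoxy-4-(methoxymethoxy)phenyl)-3-(trityloxy)propan-2-yl]-5-methoxyphenyl}acrylate F2. With no carbonyl left at C3, KOtBu in THF at 0 °C closes ring B by SNAr to tert-butyl (E)-3-{(2S,3R)-7-methoxy-2-[3,5-dimethoxy-4-(methoxymethoxy)phenyl]-3-[(trityloxy)methyl]-2,3-dihydrobenzofuran-5-yl}acrylate F3. The acidolysis of step 7 then removes the trityl, MOM and tert-butyl groups together, so the route is rejoined at 14.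

Step 3. Transfer of the aryl group from the pinacol boronate to palladium may be slow under base-free oxidative conditions, so that protodeboronation or homocoupling takes over. Fallback: 5 is converted by ipso-iododeboronation (NaI, TsN(Cl)Na, aqueous THF, rt) into (S)-3-[2-(2-fluoro-5-iodo-3-methoxyphenyl)acetyl]-4-isopropyloxazolidin-2-one F4. This undergoes a classical Mizoroki–Heck reaction with 6 (Pd(OAc)2, P(o-tol)3, Et3N, MeCN, 80 °C) and rejoins the route at 7.

Step 6. Hydride may attack the endocyclic carbamate carbonyl of the hindered imide, or the basic medium may cause β-elimination of the aryloxide from the C3 enolate and open ring B. Fallback: 12 is hydrolysed with LiOH/H2O2 in THF/H2O at 0 °C (hydroperoxide attacks the exocyclic carbonyl) to (2S,3S)-5-[(E)-3-(tert-butoxy)-3-oxoprop-1-en-1-yl]-7-methoxy-2-[3,5-dimethoxy-4-(methoxymethoxy)phenyl]-2,3-dihydrobenzofuran-3-carboxylic acid F5. The acid is reduced chemoselectively with BH3·SMe2 in THF at 0 °C and rejoins the route at 13.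

**Further compounds**

F1 | step 5 | tert-butyl (E)-3-{3-[(1S,2R)-1,3-dihydroxy-1-(3,5-dimethoxy-4-(methoxymethoxy)phenyl)propan-2-yl]-4-fluoro-5-methoxyphenyl}acrylate | COCOc1c(OC)cc([C@@H](O)[C@@H](CO)c2cc(/C=C/C(=O)OC(C)(C)C)cc(OC)c2F)cc1OC
F2 | step 5 | tert-butyl (E)-3-{4-fluoro-3-[(1S,2R)-1-hydroxy-1-(3,5-dimethoxy-4-(methoxymethoxy)phenyl)-3-(trityloxy)propan-2-yl]-5-methoxyphenyl}acrylate | COCOc1c(OC)cc([C@@H](O)[C@@H](COC(c4ccccc4)(c5ccccc5)c6ccccc6)c2cc(/C=C/C(=O)OC(C)(C)C)cc(OC)c2F)cc1OC
F3 | step 5 | tert-butyl (E)-3-{(2S,3R)-7-methoxy-2-[3,5-dimethoxy-4-(methoxymethoxy)phenyl]-3-[(trityloxy)methyl]-2,3-dihydrobenzofuran-5-yl}acrylate | COCOc1c(OC)cc([C@H]2Oc3c(OC)cc(/C=C/C(=O)OC(C)(C)C)cc3[C@@H]2COC(c4ccccc4)(c5ccccc5)c6ccccc6)cc1OC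
F4 | step 3 | (S)-3-[2-(2-fluoro-5-iodo-3-methoxyphenyl)acetyl]-4-isopropyloxazolidin-2-one | COc1cc(I)cc(CC(=O)N2[C@@H](C(C)C)COC2=O)c1F
F5 | step 6 | (2S,3S)-5-[(E)-3-(tert-butoxy)-3-oxoprop-1-en-1-yl]-7-methoxy-2-[3,5-dimethoxy-4-(methoxymethoxy)phenyl]-2,3-dihydrobenzofuran-3-carboxylic acid | COCOc1c(OC)cc([C@H]2Oc3c(OC)cc(/C=C/C(=O)OC(C)(C)C)cc3[C@@H]2C(=O)O)cc1OC
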